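The readings come from a simulation on assumed constants.

In a one-step world, one X makes one Z until X is gone, so X is the limiting reagent whenever it is charged below E.

in all of them: E 0.020 M
- south-west: X 0.19 equiv; J 0.50 equiv; run made earlier
- north-east: X 2.1 equiv; J 0.50 equiv; run made earlier
- violet: X 0.470 equiv; J 0.500 equiv; time 3.0 min
- blue: X 0.950 equiv; J 0.500 equiv; time 3.0 min
- teal: X 2.80 equiv; J 0.500 equiv; time 3.0 min
- ochre: X 1.90 equiv; J 0.500 equiv; time 3.0 min
- grey: X 0.310 equiv; J 0.500 equiv; time 3.0 min

| run | time / s | Z / % |
|---|---|---|
| south-west | 20.0 | 11.5 |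
| south-west | 40.0 | 14.6 |
| south-west | 60.0 | 17.0 |
| south-west | 80.0 | 17.6 |
| south-west | 120 | 18.3 |
| north-east | 10.0 | 71.8 |
| north-east | 25.0 | 80.4 |
| north-east | 40.0 | 83.4 |
| north-east | 60.0 | 87.9 |
| north-east | 90.0 | 90.8 |
| north-east | 120 | 92.3 |

(scatter of a reading: 0.5 percentage points)

- the numbers in the tables scatter by 0.5 percentage points (one standard deviation)
- a reading or a percentage of Z counts all its forms, free or not

* all flasks from highest to lowest amount of Z, in percent of the E charged, at 3.0 min (violet / blue / teal / ochre / grey)
* the same order at 40 s (violet / blue / teal / ochre / grey)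
* the amount of Z, in percent of the E charged of the flask you put first, at 3.0 min
* the amount of Z, in percent of the E charged of the flask you put last, at 3.0 min

The south-west run looks like that world: 0.19 equiv of X gives 18.3% of Z at 120 s, and the curve flattens. But the north-east run doesn't. In north-east X is charged in excess, Z reaches 71.8% at 10.0 s, and then it creeps to 92.3% at 120 s.

So I assume that Z up to J's charge costs one X each and that later Z costs more. From north-east, X charged less J, divided by Z less J, is 3.78 equiv of X per Z: this is the late price, the X spent per Z made beyond J's charge. It is a reading with scatter, taken while Z was still creeping.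

Going round with it, finishing E takes 2.39 equiv of X, and teal is charged 2.80 equiv, so by this price teal can finish its E. Ochre comes to 87.0% and blue to 61.9%. Grey stays below J's charge and follows its X, at 31.0%.

The forecast gives teal > ochre > blue > violet > grey at 40 s and teal > ochre > blue > violet > grey at 3.0 min, with teal at 96.5% (93.5% to 99.5%) and grey at 30.8% (29.5% to 31.5%) at 3.0 min, holding that “each further Z costs extra X”. It puts ochre at 93 and blue at 68 per cent, where I have the figures above.

The flasks give teal > ochre > blue > violet > grey at 40 s and teal > ochre > blue > violet > grey at 3.0 min, where teal stands at 99.9%, ochre at 88.8%, blue at 60.6% and grey at 29.6%.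

    G + J ⇌ Q (K = 1.10 × 10⁶ M⁻¹, k = 53.0 M⁻¹ s⁻¹)
    E + X ⇌ G + Z (K = 1.50, k = 13.0 M⁻¹ s⁻¹)
    X + G ⇌ D, settled at all times (K = 14000 M⁻¹)
    X + Z ⇌ Qo, settled at all times (K = 2100 M⁻¹)

Grey has 0.35% of its X left at 3.00 min, and its Z stops at 29.6% because X wears away: with that wearing away taken out, the same flask gives 99.9%. The passing of G + J into Q is a part of what holds grey up, for without it grey gives 16.5%. Z in grey moves by 5 points, outside the forecast's range, at 0.252 equiv or 0.374 equiv of X. A flask like grey with 0.780 equiv of X reckons at 57.4% by the late price and stands at 54.8%.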